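**Assumption:** the target SMILES has no stereocentre and no stereogenic double bond, so the compound is achiral and nothing needs enantiocontrol. Stereocentres in intermediates are carried as racemic/diastereomeric mixtures (drawn without descriptors) and are all erased on aromatisation.

## Retrosynthetic overview

1. Target 20 ← hydrogenolysis of the two benzyl ethers of phenol 19.
2. 19 ← isoaromatisation of 6-arylidene-3-methoxycyclohexenone 17: the ketone becomes the phenol and the vinylogous ester becomes ArOMe, which fixes the OH/OMe/benzyl pattern.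
3. 17 ← key C–C bond: intermolecular aldol (then dehydration) of the α′-lithium enolate of vinylogous ester 12 with 4-(benzyloxy)benzaldehyde 13.
4. 12 ← 5-substituted cyclohexane-1,3-dione 11 ← Michael addition / Claisen cyclisation of dimethyl malonate 7 onto enone 6, then hydrolysis and decarboxylation.
5. 6 ← Wittig of aldehyde 4 ← 3-(3-hydroxyphenyl)propanoic acid 1. Only the central ring is built (as a cyclohexanedione in step 5, aromatised in step 10); both outer rings are bought.

## Route

**Step 1**
Reactants: 1 3-(3-hydroxyphenyl)propanoic acid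
Product: 2 benzyl 3-[3-(benzyloxy)phenyl]propanoate
Conditions: BnBr (2.3 equiv), K2CO3 (3 equiv), DMF, 60 °C
Reagents that add atoms: benzyl bromide, BrCc1ccccc1
Why: Williamson O-alkylation of the phenoxide and SN2 esterification of the carboxylate both go cleanly with a benzylic bromide, and the aryl benzyl ether survives every later base, acid and hydride step until the final hydrogenolysis.

**Step 2**
Reactants: 2 benzyl 3-[3-(benzyloxy)phenyl]propanoate
Product: 3 3-[3-(benzyloxy)phenyl]propan-1-ol
Conditions: LiAlH4 (1.2 equiv), THF, 0 °C to rt; Fieser work-up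
Reagents that add atoms: none
Why: Hydride reduction of the ester to the primary alcohol leaves the aryl benzyl ether untouched, and the benzyl alcohol co-product is removed by chromatography.

**Step 3**
Reactants: 3 3-[3-(benzyloxy)phenyl]propan-1-ol
Product: 4 3-[3-(benzyloxy)phenyl]propanal
Conditions: Dess–Martin periodinane (1.2 equiv), CH2Cl2, rt
Reagents that add atoms: none
Why: Dess–Martin oxidation stops at the aldehyde under neutral anhydrous conditions, with no over-oxidation and no aldol self-condensation.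

**Step 4**
Reactants: 4 3-[3-(benzyloxy)phenyl]propanal; 5 1-(triphenylphosphoranylidene)propan-2-one
Product: 6 (3E)-6-[3-(benzyloxy)phenyl]hex-3-en-2-one
Conditions: toluene, 90 °C
Reagents that add atoms: none
Why: Wittig olefination with a stabilised acyl ylide gives the (E)-enone selectively and avoids the self-condensation that a base-mediated aldol of this enolisable aldehyde with acetone would risk.

**Step 5**
Reactants: 6 (3E)-6-[3-(benzyloxy)phenyl]hex-3-en-2-one; 7 dimethyl malonate
Product: 9 methyl 6-{2-[3-(benzyloxy)phenyl]ethyl}-2,4-dioxocyclohexane-1-carboxylate, via Michael adduct 8 (not isolated)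
Conditions: NaOMe (1.1 equiv), MeOH, reflux; then cold 1 M HCl
Reagents that add atoms: none
Why: Michael addition of the malonate anion to the enone is followed in the same pot by intramolecular Claisen (Dieckmann-type) condensation of the methyl ketone onto a malonate ester, pulled forward by formation of the stabilised 1,3-dione enolate (the classical dihydroresorcinol synthesis); the stereocentres are irrelevant.

**Step 6**
Reactants: 9 methyl 6-{2-[3-(benzyloxy)phenyl]ethyl}-2,4-dioxocyclohexane-1-carboxylate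
Product: 11 5-{2-[3-(benzyloxy)phenyl]ethyl}cyclohexane-1,3-dione, via β-keto acid 10 (not isolated)
Conditions: 2 M aq. NaOH, reflux; then 6 M HCl to pH 1, 85 °C
Reagents that add atoms: sodium hydroxide, [Na+].[OH-] (its oxygen is held only by intermediate 10)
Why: Saponification followed by thermal decarboxylation of the β-keto acid gives the symmetrical 5-substituted dione, and the aryl benzyl ether tolerates brief hot dilute HCl.

**Step 7**
Reactants: 11 5-{2-[3-(benzyloxy)phenyl]ethyl}cyclohexane-1,3-dione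
Product: 12 5-{2-[3-(benzyloxy)phenyl]ethyl}-3-methoxycyclohex-2-en-1-one (racemic)
Conditions: MeOH, TsOH·H2O (5 mol%), 3 Å MS, reflux
Reagents that add atoms: methanol, CO
Why: Acid-catalysed enol etherification of a symmetrical 1,3-dione gives a single vinylogous methyl ester, which decides which ring oxygen ends up as OMe and which as OH.

**Step 8**
Reactants: 12 5-{2-[3-(benzyloxy)phenyl]ethyl}-3-methoxycyclohex-2-en-1-one; 13 4-(benzyloxy)benzaldehyde
Product: 15 6-{[4-(benzyloxy)phenyl](hydroxy)methyl}-5-{2-[3-(benzyloxy)phenyl]ethyl}-3-methoxycyclohex-2-en-1-one (diastereomer mixture), via lithium enolate 14 (not isolated)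
Conditions: LDA (1.15 equiv, commercial solution), THF, −78 °C; then 13 (1.2 equiv), −78 °C; AcOH quench at −78 °C
Reagents that add atoms: lithium diisopropylamide, [Li]N(C(C)C)C(C)C (its lithium is held only by intermediate 14)
Why: LDA deprotonates a 3-alkoxyenone kinetically at the α′-carbon C6 (Stork–Danheiser enolate), and aldol addition to the non-enolisable aldehyde forms the ring–CH(OH)Ar bond next to the side-chain carbon C5; the new stereocentres are left uncontrolled because steps 9 and 10 remove them all.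

**Step 9**
Reactants: 15 6-{[4-(benzyloxy)phenyl](hydroxy)methyl}-5-{2-[3-(benzyloxy)phenyl]ethyl}-3-methoxycyclohex-2-en-1-one
Product: 17 (6E)-6-[4-(benzyloxy)benzylidene]-5-{2-[3-(benzyloxy)phenyl]ethyl}-3-methoxycyclohex-2-en-1-one, via mesylate 16 (not isolated)
Conditions: MsCl (1.5 equiv), Et3N (3 equiv), CH2Cl2, 0 °C; then DBU (2 equiv), rt
Reagents that add atoms: methanesulfonyl chloride, CS(=O)(=O)Cl (its CH3SO2 group is held only by intermediate 16)
Why: Mesylation and E1cB elimination of the β-mesyloxy ketone complete the aldol condensation under non-hydrolytic conditions and give the thermodynamically preferred (E)-arylidene enone.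

**Step 10**
Reactants: 17 (6E)-6-[4-(benzyloxy)benzylidene]-5-{2-[3-(benzyloxy)phenyl]ethyl}-3-methoxycyclohex-2-en-1-one
Product: 19 2-[4-(benzyloxy)benzyl]-3-{2-[3-(benzyloxy)phenyl]ethyl}-5-methoxyphenol, via dienone tautomer 18 (not isolated)
Conditions: RhCl3·3H2O (5 mol%), MeOH, 90 °C (sealed tube), N2
Reagents that add atoms: none
Why: Rhodium hydride addition/β-hydride elimination moves the exocyclic C=C into the ring (isoaromatisation) and the resulting 4H-dienone tautomerises to the phenol, driven by aromatic stabilisation and erasing the C5 stereocentre; methanol as solvent keeps any alkoxy exchange at the vinylogous ester degenerate.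

**Step 11**
Reactants: 19 2-[4-(benzyloxy)benzyl]-3-{2-[3-(benzyloxy)phenyl]ethyl}-5-methoxyphenol
Product: 20 2-(4-hydroxybenzyl)-3-[2-(3-hydroxyphenyl)ethyl]-5-methoxyphenol (IN1159)
Conditions: H2 (1 atm), 10% Pd/C, EtOAc–MeOH, rt
Reagents that add atoms: none
Why: Catalytic hydrogenolysis cleaves both aryl benzyl ethers, while the aryl methyl ether, the arenes and the diarylmethane and bibenzyl C–C bonds are inert.

## Compound list

1 | 3-(3-hydroxyphenyl)propanoic acid | OC(=O)CCc1cccc(O)c1 | starting material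
2 | benzyl 3-[3-(benzyloxy)phenyl]propanoate | O=C(CCc1cccc(OCc2ccccc2)c1)OCc1ccccc1 | intermediate
3 | 3-[3-(benzyloxy)phenyl]propan-1-ol | OCCCc1cccc(OCc2ccccc2)c1 | intermediate
4 | 3-[3-(benzyloxy)phenyl]propanal | O=CCCc1cccc(OCc2ccccc2)c1 | intermediate
5 | 1-(triphenylphosphoranylidene)propan-2-one | CC(=O)C=P(c1ccccc1)(c1ccccc1)c1ccccc1 | starting material
6 | (3E)-6-[3-(benzyloxy)phenyl]hex-3-en-2-one | CC(=O)/C=C/CCc1cccc(OCc2ccccc2)c1 | intermediate
7 | dimethyl malonate | COC(=O)CC(=O)OC | starting material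
8 | dimethyl 2-{1-[3-(benzyloxy)phenyl]-5-oxohexan-3-yl}propanedioate (Michael adduct, racemic) | COC(=O)C(C(=O)OC)C(CC(C)=O)CCc1cccc(OCc2ccccc2)c1 | intermediate (not isolated)
9 | methyl 6-{2-[3-(benzyloxy)phenyl]ethyl}-2,4-dioxocyclohexane-1-carboxylate (racemic, diastereomer/tautomer mixture) | COC(=O)C1C(=O)CC(=O)CC1CCc1cccc(OCc2ccccc2)c1 | intermediate
10 | 6-{2-[3-(benzyloxy)phenyl]ethyl}-2,4-dioxocyclohexane-1-carboxylic acid (racemic) | OC(=O)C1C(=O)CC(=O)CC1CCc1cccc(OCc2ccccc2)c1 | intermediate (not isolated)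
11 | 5-{2-[3-(benzyloxy)phenyl]ethyl}cyclohexane-1,3-dione | O=C1CC(=O)CC(CCc2cccc(OCc3ccccc3)c2)C1 | intermediate
12 | 5-{2-[3-(benzyloxy)phenyl]ethyl}-3-methoxycyclohex-2-en-1-one (racemic) | COC1=CC(=O)CC(CCc2cccc(OCc3ccccc3)c2)C1 | intermediate
13 | 4-(benzyloxy)benzaldehyde | O=Cc1ccc(OCc2ccccc2)cc1 | starting material
14 | lithium 3-{2-[3-(benzyloxy)phenyl]ethyl}-5-methoxycyclohexa-1,5-dien-1-olate (racemic) | [Li]OC1=CC(CCc2cccc(OCc3ccccc3)c2)CC(OC)=C1 | intermediate (not isolated)
15 | 6-{[4-(benzyloxy)phenyl](hydroxy)methyl}-5-{2-[3-(benzyloxy)phenyl]ethyl}-3-methoxycyclohex-2-en-1-one (racemic diastereomer mixture) | COC1=CC(=O)C(C(O)c2ccc(OCc3ccccc3)cc2)C(CCc2cccc(OCc3ccccc3)c2)C1 | intermediate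
16 | [4-(benzyloxy)phenyl](6-{2-[3-(benzyloxy)phenyl]ethyl}-4-methoxy-2-oxocyclohex-3-en-1-yl)methyl methanesulfonate (diastereomer mixture) | COC1=CC(=O)C(C(OS(C)(=O)=O)c2ccc(OCc3ccccc3)cc2)C(CCc2cccc(OCc3ccccc3)c2)C1 | intermediate (not isolated)
17 | (6E)-6-[4-(benzyloxy)benzylidene]-5-{2-[3-(benzyloxy)phenyl]ethyl}-3-methoxycyclohex-2-en-1-one (racemic) | COC1=CC(=O)/C(=C/c2ccc(OCc3ccccc3)cc2)C(CCc2cccc(OCc3ccccc3)c2)C1 | intermediate
18 | 2-[4-(benzyloxy)benzyl]-3-{2-[3-(benzyloxy)phenyl]ethyl}-5-methoxycyclohexa-2,5-dien-1-one | COC1=CC(=O)C(Cc2ccc(OCc3ccccc3)cc2)=C(CCc2cccc(OCc3ccccc3)c2)C1 | intermediate (not isolated)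
19 | 2-[4-(benzyloxy)benzyl]-3-{2-[3-(benzyloxy)phenyl]ethyl}-5-methoxyphenol | COc1cc(O)c(Cc2ccc(OCc3ccccc3)cc2)c(CCc2cccc(OCc3ccccc3)c2)c1 | intermediate
20 | 2-(4-hydroxybenzyl)-3-[2-(3-hydroxyphenyl)ethyl]-5-methoxyphenol (IN1159) | COc1cc(O)c(Cc2ccc(O)cc2)c(CCc2cccc(O)c2)c1 | target

## Step count

Total steps: 11. Longest linear sequence: 11 (1 → 20); the partners 5, 7 and 13 are purchased.

## Three steps most likely to fail, with fallbacks

**Step 10 (isoaromatisation; risk: slow double-bond migration or partial hydrolysis of the vinylogous ester).** The fallback sets out from 17 and comes back at 19, replacing the isomerisation by a reduction/dehydrogenation pair. Rh-catalysed 1,4-hydrosilylation of the exocyclic enone of 17 (Et3SiH, (Ph3P)3RhCl cat., benzene, 60 °C) gives triethyl[(2-[4-(benzyloxy)benzyl]-3-{2-[3-(benzyloxy)phenyl]ethyl}-5-methoxycyclohexa-1,5-dien-1-yl)oxy]silane F4. This 1,3-cyclohexadiene is dehydrogenated with DDQ (1.0 equiv, benzene, rt) to the aryl silyl ether {2-[4-(benzyloxy)benzyl]-3-{2-[3-(benzyloxy)phenyl]ethyl}-5-methoxyphenoxy}triethylsilane F5. TBAF (THF, 0 °C) then frees phenol 19.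

**Step 8 (aldol; risk: retro-aldol on quench or proton transfer to the γ-dienolate).** The fallback sets out from 12 (through the same enolate 14) and comes back at 19, bypassing steps 8–10. The enolate is alkylated instead with commercial 4-(benzyloxy)benzyl bromide (LDA, THF–DMPU, −78 to 0 °C, Stork–Danheiser alkylation) to give 6-[4-(benzyloxy)benzyl]-5-{2-[3-(benzyloxy)phenyl]ethyl}-3-methoxycyclohex-2-en-1-one F3. Pd(II)-catalysed aerobic dehydrogenation (Pd(TFA)2, 2-(dimethylamino)pyridine, TsOH, O2, DMSO, 80 °C) then aromatises F3 to 19.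

**Step 5 (Michael/Claisen annulation; risk: enone deconjugation or self-condensation under methoxide).** The fallback sets out from aldehyde 4 and comes back at keto acid 10 (and so at 11), swapping the roles of acceptor and donor. Horner–Wadsworth–Emmons olefination of 4 (triethyl phosphonoacetate, NaH, THF, 0 °C) gives ethyl (2E)-5-[3-(benzyloxy)phenyl]pent-2-enoate F1. Michael addition of ethyl acetoacetate and Claisen ring closure (NaOEt, EtOH, reflux) give ethyl 6-{2-[3-(benzyloxy)phenyl]ethyl}-2,4-dioxocyclohexane-1-carboxylate F2. Saponification of F2 under the step 6 conditions gives the same acid 10, which decarboxylates to 11.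

## Further compounds

F1 | step 5 | ethyl (2E)-5-[3-(benzyloxy)phenyl]pent-2-enoate | CCOC(=O)/C=C/CCc1cccc(OCc2ccccc2)c1
F2 | step 5 | ethyl 6-{2-[3-(benzyloxy)phenyl]ethyl}-2,4-dioxocyclohexane-1-carboxylate | CCOC(=O)C1C(=O)CC(=O)CC1CCc1cccc(OCc2ccccc2)c1
F3 | step 8 | 6-[4-(benzyloxy)benzyl]-5-{2-[3-(benzyloxy)phenyl]ethyl}-3-methoxycyclohex-2-en-1-one | COC1=CC(=O)C(Cc2ccc(OCc3ccccc3)cc2)C(CCc2cccc(OCc3ccccc3)c2)C1
F4 | step 10 | triethyl[(2-[4-(benzyloxy)benzyl]-3-{2-[3-(benzyloxy)phenyl]ethyl}-5-methoxycyclohexa-1,5-dien-1-yl)oxy]silane | CC[Si](CC)(CC)OC1=C(Cc2ccc(OCc3ccccc3)cc2)C(CCc2cccc(OCc3ccccc3)c2)CC(OC)=C1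
F5 | step 10 | {2-[4-(benzyloxy)benzyl]-3-{2-[3-(benzyloxy)phenyl]ethyl}-5-methoxyphenoxy}triethylsilane | CC[Si](CC)(CC)Oc1cc(OC)cc(CCc2cccc(OCc3ccccc3)c2)c1Cc1ccc(OCc2ccccc2)cc1
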